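**Retrosynthetic overview**

- The (E)-enone Cα=Cβ bond is cut by a Claisen–Schmidt disconnection into an 8-acetyl-(3S)-3-hydroxy-5-methoxy-2,2-dimethylchroman and O-protected 4-hydroxybenzaldehyde.
- The route rests on one feature: the carbinol carbon C3 (S) and the benzylic methylene C4 of the pyran ring are the two carbons of the cis C3=C4 double bond of 8-acetyl-5-methoxy-2,2-dimethyl-2H-chromene. C2 is quaternary, so C3 is the only stereocentre.
- Mn–salen oxygen transfer to that double bond forms the C3–O and C4–O bonds of a cis-fused oxirane; hydrogenolysis of the benzylic C4–O bond then leaves the C3 alcohol.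
- The chromene comes from paeonol by O-propargylation and a thermal Claisen/[1,5]-H/oxa-6π cascade at its only free ortho carbon.
- Ring order: paeonol benzene ring (bought), pyran ring (step 2), oxirane (step 3, opened in step 4); the second benzene ring arrives with the aldehyde.

Key step: step 3

Remark (assumption): the (S,S)-salen ligand is assigned to the (3S,4S)-oxide by analogy with the parent 2,2-dimethyl-2H-chromene, whose CIP priority pattern at C3 and C4 is the same as here; the sense of induction would be confirmed on the first batch.

**Route**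

Step 1
Reactants: 1 paeonol (1-(2-hydroxy-4-methoxyphenyl)ethanone); 2 3-chloro-3-methylbut-1-yne
Product: 3 1-[4-methoxy-2-(2-methylbut-3-yn-2-yloxy)phenyl]ethanone
Conditions: K2CO3, KI (cat.), CuI (cat.), DMF, 65 °C
Reagents that add atoms: none
Why: Copper-assisted propargylic substitution (copper acetylide/propargyl cation pathway) is the standard O-alkylation of phenols with tertiary propargylic chlorides, and carbonate in DMF should free the chelated ortho-acyl phenoxide for attack at the tertiary carbon.

Step 2
Reactants: 3 1-[4-methoxy-2-(2-methylbut-3-yn-2-yloxy)phenyl]ethanone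
Product: 7 1-(5-methoxy-2,2-dimethyl-2H-chromen-8-yl)ethanone, via allenyl cyclohexadienone 4 (not isolated), via allenylphenol 5 (not isolated), via ortho-quinone methide 6 (not isolated)
Conditions: PhNEt2, 185 °C
Reagents that add atoms: none
Why: The aromatic propargyl Claisen rearrangement can only go to the free ortho carbon between the ether oxygen and the methoxy group (the other ortho carbon carries the acetyl group), and enolisation, [1,5]-hydrogen shift and oxa-6π electrocyclisation should then close the 2,2-dimethylpyran ring as a single regioisomer.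

Step 3
Reactants: 7 1-(5-methoxy-2,2-dimethyl-2H-chromen-8-yl)ethanone
Product: 8 1-[(3S,4S)-3,4-epoxy-5-methoxy-2,2-dimethyl-3,4-dihydro-2H-chromen-8-yl]ethanone
Conditions: (S,S)-Jacobsen Mn(salen)Cl catalyst (4 mol %), 4-phenylpyridine N-oxide (0.2 equiv), aq. NaOCl (Na2HPO4 buffer, pH 11.3), CH2Cl2, 0 °C
Reagents that add atoms: sodium hypochlorite, [Na+].[O-]Cl
Why: Hypochlorite oxidises the Mn(III)–salen complex to a Mn(V)=O species (the N-oxide serves as axial ligand), which transfers oxygen to the electron-rich cis C3=C4 styrenyl double bond by side-on approach, the C3–O bond forming first to leave a C4 benzylic radical that collapses onto oxygen. The closest known reaction is the Jacobsen–Katsuki epoxidation of 2,2-dimethyl-2H-chromenes, the alkene class for which this catalyst is most selective. The oxirane closes by this stepwise [2+1] oxygen-atom transfer (3-exo radical collapse), and the six-membered ring permits only cis fusion, so no cis/trans leakage can occur. C3 is set in the enantio-determining first C–O bond formation by the (S,S)-diaminocyclohexane backbone and its tert-butyl groups, which should expose the face leading to 3S, and C4 (4S) then follows from the ring constraint. The step needs enantiofacial selectivity and chemoselectivity for the alkene over the aryl methyl ketone: the flat cis alkene next to the C2 gem-dimethyl group should secure the first, and the cold, basic, biphasic medium, in which haloform chlorination of the ketone is slow and the acid-labile benzylic oxide is protected, should secure the second.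

Step 4
Reactants: 8 1-[(3S,4S)-3,4-epoxy-5-methoxy-2,2-dimethyl-3,4-dihydro-2H-chromen-8-yl]ethanone
Product: 9 1-[(3S)-3-hydroxy-5-methoxy-2,2-dimethyl-3,4-dihydro-2H-chromen-8-yl]ethanone
Conditions: H2 (1 atm), 10% Pd/C, EtOAc, rt, stopped when 8 is consumed
Reagents that add atoms: none
Why: Palladium-catalysed hydrogenolysis of a benzylic epoxide cleaves only the C4–O bond, which is benzylic and flanked by two ortho oxygen donors, so the C3–O bond and its S configuration are untouched, while the aryl ketone, deactivated by its ortho and para oxygen donors, should be reduced far more slowly at 1 atm.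

Step 5
Reactants: 10 4-hydroxybenzaldehyde
Product: 11 4-(methoxymethoxy)benzaldehyde
Conditions: MOMCl, K2CO3, acetone, 0 °C to rt
Reagents that add atoms: chloromethyl methyl ether (MOMCl), COCCl
Why: Williamson-type O-alkylation of the acidic phenol with the highly reactive α-chloro ether should give the MOM ether cleanly, and the aldehyde is inert under these conditions.

Step 6
Reactants: 9 1-[(3S)-3-hydroxy-5-methoxy-2,2-dimethyl-3,4-dihydro-2H-chromen-8-yl]ethanone; 11 4-(methoxymethoxy)benzaldehyde
Product: 13 (E)-1-[(3S)-3-hydroxy-5-methoxy-2,2-dimethyl-3,4-dihydro-2H-chromen-8-yl]-3-[4-(methoxymethoxy)phenyl]prop-2-en-1-one, via aldol adduct 12 (not isolated)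
Conditions: KOH, EtOH/H2O, rt
Reagents that add atoms: none
Why: In this Claisen–Schmidt condensation the methyl ketone is the only enolisable carbonyl and the aldehyde cannot enolise, E1cB dehydration of the aldol gives the conjugated (E)-enone under thermodynamic control, and the C3 carbinol, which is not next to any acidifying group, cannot epimerise.

Step 7
Reactants: 13 (E)-1-[(3S)-3-hydroxy-5-methoxy-2,2-dimethyl-3,4-dihydro-2H-chromen-8-yl]-3-[4-(methoxymethoxy)phenyl]prop-2-en-1-one
Product: 14 (E)-1-[(3S)-3-hydroxy-5-methoxy-2,2-dimethyl-3,4-dihydro-2H-chromen-8-yl]-3-(4-hydroxyphenyl)prop-2-en-1-one (target, CNP0291031.1)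
Conditions: conc. HCl (cat.), MeOH, 40 °C
Reagents that add atoms: none
Why: Acid-catalysed acetal cleavage of the MOM ether through its oxocarbenium ion, trapped by methanol, should free the phenol, while the chroman ether, the secondary alcohol and the enone tolerate dilute methanolic acid and no 2'-hydroxyl is present to close a flavanone.

**Compound list**

1 | paeonol, 1-(2-hydroxy-4-methoxyphenyl)ethanone | COc1ccc(C(C)=O)c(O)c1 | starting material
2 | 3-chloro-3-methylbut-1-yne | CC(C)(Cl)C#C | starting material
3 | 1-[4-methoxy-2-(2-methylbut-3-yn-2-yloxy)phenyl]ethanone | COc1ccc(C(C)=O)c(OC(C)(C)C#C)c1 | intermediate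
4 | 2-acetyl-5-methoxy-6-(3-methylbuta-1,2-dien-1-yl)cyclohexa-2,4-dien-1-one (racemic, transient) | COC1=CC=C(C(C)=O)C(=O)C1C=C=C(C)C | intermediate
5 | 1-[2-hydroxy-4-methoxy-3-(3-methylbuta-1,2-dien-1-yl)phenyl]ethanone | COc1ccc(C(C)=O)c(O)c1C=C=C(C)C | intermediate
6 | (6Z)-2-acetyl-5-methoxy-6-(3-methylbut-2-en-1-ylidene)cyclohexa-2,4-dien-1-one | O=C1C(C(C)=O)=CC=C(OC)/C1=C/C=C(C)C | intermediate
7 | 1-(5-methoxy-2,2-dimethyl-2H-chromen-8-yl)ethanone | COc1ccc(C(C)=O)c2c1C=CC(C)(C)O2 | intermediate
8 | 1-[(3S,4S)-3,4-epoxy-5-methoxy-2,2-dimethyl-3,4-dihydro-2H-chromen-8-yl]ethanone | COc1ccc(C(C)=O)c2c1[C@H]3[C@H](O3)C(C)(C)O2 | intermediate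
9 | 1-[(3S)-3-hydroxy-5-methoxy-2,2-dimethyl-3,4-dihydro-2H-chromen-8-yl]ethanone | COc1ccc(C(C)=O)c2c1C[C@H](O)C(C)(C)O2 | intermediate
10 | 4-hydroxybenzaldehyde | O=Cc1ccc(O)cc1 | starting material
11 | 4-(methoxymethoxy)benzaldehyde | COCOc1ccc(C=O)cc1 | intermediate
12 | 3-hydroxy-1-[(3S)-3-hydroxy-5-methoxy-2,2-dimethyl-3,4-dihydro-2H-chromen-8-yl]-3-[4-(methoxymethoxy)phenyl]propan-1-one (both epimers at the new carbinol carbon) | COc1ccc(C(=O)CC(O)c2ccc(OCOC)cc2)c2c1C[C@H](O)C(C)(C)O2 | intermediate
13 | (E)-1-[(3S)-3-hydroxy-5-methoxy-2,2-dimethyl-3,4-dihydro-2H-chromen-8-yl]-3-[4-(methoxymethoxy)phenyl]prop-2-en-1-one | COc1ccc(C(=O)/C=C/c2ccc(OCOC)cc2)c2c1C[C@H](O)C(C)(C)O2 | intermediate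
14 | (E)-1-[(3S)-3-hydroxy-5-methoxy-2,2-dimethyl-3,4-dihydro-2H-chromen-8-yl]-3-(4-hydroxyphenyl)prop-2-en-1-one | COc1ccc(C(=O)/C=C/c2ccc(O)cc2)c2c1C[C@H](O)C(C)(C)O2 | target

**Step count**

Total steps: 7. Longest linear sequence: 6 (steps 1, 2, 3, 4, 6, 7); step 5 is a one-step side branch.

**Steps most likely to fail**

Step 3. The peri 5-methoxy group and the neighbouring 8-acetyl/ring-oxygen pair may disturb the side-on approach, so facial discrimination could fall short, and partial opening of the electron-rich benzylic oxide could erode the material further. The fallback keeps the epoxidation and secures enantiopurity by diastereomer separation instead of catalyst control alone. It sets out from compound 9 of insufficient enantiomeric purity. Esterification with (S)-2-methoxy-2-phenylacetic acid (DCC, DMAP, CH2Cl2, 0 °C) should give (3S)-8-acetyl-5-methoxy-2,2-dimethyl-3,4-dihydro-2H-chromen-3-yl (2S)-2-methoxy-2-phenylacetate F1, together with a little of the diastereomer (3R)-8-acetyl-5-methoxy-2,2-dimethyl-3,4-dihydro-2H-chromen-3-yl (2S)-2-methoxy-2-phenylacetate F2 from the minor enantiomer. F2 would be removed by crystallisation or chromatography. Methanolysis of F1 (K2CO3, MeOH, rt) comes back to the route at compound 9.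

Step 4. The aryl methyl ketone could be over-reduced, or the oxide could isomerise on palladium to a chromanone. The fallback replaces catalytic hydrogenolysis by nucleophilic opening and radical dehalogenation, and sets out from compound 8. Bromide (LiBr, AcOH, THF, 0 °C) should open the oxide at the benzylic C4 with inversion and leave the C3–O bond untouched, giving 1-[(3R,4R)-4-bromo-3-hydroxy-5-methoxy-2,2-dimethyl-3,4-dihydro-2H-chromen-8-yl]ethanone F3. The C3 descriptor changes only because bromine raises the CIP rank of C4; the geometry at C3 is unchanged. Reduction of the benzylic C–Br bond with Bu3SnH and AIBN in toluene at 80 °C, to which the ketone is inert, comes back to the route at compound 9.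

Step 1. The phenol of paeonol is hydrogen-bonded to the acetyl group and flanked by it, so O-alkylation by the hindered tertiary chloride may stall while the chloride is lost by elimination. The fallback forms the C–C bond first and the C–O bond second, and sets out from compound 1. Heating with 3-methylbut-2-enal, phenylboronic acid and catalytic acetic acid in toluene under Dean–Stark conditions should hydroxyalkylate the only free ortho carbon through 1-[5-methoxy-4-(2-methylprop-1-en-1-yl)-2-phenyl-4H-1,3,2-benzodioxaborin-8-yl]ethanone F4. On continued heating F4 should fragment to the ortho-quinone methide 6, which closes by oxa-6π electrocyclisation. The sequence bypasses compound 3 and comes back to the route at compound 7.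

**Further compounds**

F1 | step 3 | (3S)-8-acetyl-5-methoxy-2,2-dimethyl-3,4-dihydro-2H-chromen-3-yl (2S)-2-methoxy-2-phenylacetate | COc1ccc(C(C)=O)c2c1C[C@H](OC(=O)[C@@H](OC)c1ccccc1)C(C)(C)O2
F2 | step 3 | (3R)-8-acetyl-5-methoxy-2,2-dimethyl-3,4-dihydro-2H-chromen-3-yl (2S)-2-methoxy-2-phenylacetate | COc1ccc(C(C)=O)c2c1C[C@@H](OC(=O)[C@@H](OC)c1ccccc1)C(C)(C)O2
F3 | step 4 | 1-[(3R,4R)-4-bromo-3-hydroxy-5-methoxy-2,2-dimethyl-3,4-dihydro-2H-chromen-8-yl]ethanone | COc1ccc(C(C)=O)c2c1[C@@H](Br)[C@H](O)C(C)(C)O2
F4 | step 1 | 1-[5-methoxy-4-(2-methylprop-1-en-1-yl)-2-phenyl-4H-1,3,2-benzodioxaborin-8-yl]ethanone | COc1ccc(C(C)=O)c2OB(c3ccccc3)OC(C=C(C)C)c12
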